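**One-step world.** In a one-step world, substrate lost appears at once as target, and a flask without substrate is finished. Birch, the flask asked about, does not fit that picture: at 8.00 d it reads target 51.4% and substrate 1.3%, so 47.3% of the charge is unseen. The next step for birch hangs on where that share sits.

| flask | substrate | reagent | free catalyst | remark | time |
|---|---|---|---|---|---|
| birch | 0.010 M | 10 mM | 2 mM | the very flask that is asked about, followed so far |  |
| oak | 0.015 M | 10 mM | 2 mM | run made earlier |  |
| flask | 0.010 M | 10.0 mM | 2.0 mM |  | 8.0 d |

| run | time / d | target / % | substrate / % |
|---|---|---|---|
| birch | 0.500 | 15.5 | 57.6 |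
| birch | 1.67 | 45.6 | 11.1 |
| birch | 3.00 | 49.8 | 4.5 |
| birch | 4.00 | 52.2 | 4.4 |
| birch | 6.00 | 52.4 | 0.5 |
| birch | 8.00 | 51.4 | 1.3 |
| oak | 0.500 | 9.2 | 68.4 |
| oak | 0.833 | 17.9 | 55.0 |
| oak | 1.25 | 27.7 | 42.7 |
| oak | 2.00 | 32.5 | 27.7 |
| oak | 4.00 | 33.2 | 23.9 |
| oak | 6.00 | 35.4 | 19.9 |

(standard deviation of a reading: 1 percentage point)

- north-east: at 8.0 d add free catalyst, 50.0% of the amount charged, then wait 15 d
- north-west: at 8.0 d add reagent, 100% of the amount charged, then wait 15 d
- south: at 8.0 d take out 90% of the target then present, then wait 15 d
- south-west: change nothing and wait 15 d more

- target taken out counts as made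
- additions bring no volume worth counting

- target, in percent of the substrate first charged, at 8.0 d
- which option adds most target ("none" when 2 percentage points or less is all one gets) (north-east / north-west / south / south-west / none)
- target present, with what was taken out counted in, in percent of the substrate first charged, after north-west
- target present, with what was taken out counted in, in percent of the substrate first charged, after south

**Reagent balance.** Birch levels off at c(target) = 5.24 mM and oak at 5.31 mM, although oak still reads substrate 19.9%. Both were charged 10 mM of reagent, and with plateaus across two substrate charges, reagent reads as the limiting reagent. Target accounts for about half of it.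

**Parked share.** Birch's target lags: at 0.500 d, 42.4% of the substrate has been lost but target reads 15.5%. The reckoning here takes this to mean that substrate first binds to the catalyst, one per catalyst, and waits there for reagent. A stalled flask then holds the parked share, the catalyst charge over the substrate charge: 20.0%. Fresh reagent should release this share and carry the free substrate with it, so north-west should reach about 73.7%. Added free catalyst meets substrate of 1.3%, against a margin of 2 percentage points. Waiting or taking target out adds no reagent. The choice is north-west.

**The forecast.** It gives 52% now, best none, 52.5% after north-west and 52.5% after south, holding that “more reagent or catalyst has nothing to convert, unless the missing 47% is a hidden reservoir”. The reckoning above parts from it on north-west.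

**The flask.** Birch stands at 51.0%. The best option is north-west, which gains 21 points and reaches 71.9%, while south stays at 51.0%.

    reagent + catalyst intermediate A → catalyst intermediate B (k = 0.170 M⁻¹ s⁻¹)
    substrate + free catalyst → catalyst intermediate A (k = 0.370 M⁻¹ s⁻¹)
    substrate + by-product → side product (k = 0.00150 M⁻¹ s⁻¹)
    catalyst intermediate B → by-product + catalyst intermediate C (k = 1.20 × 10⁻⁴ s⁻¹)
    2 reagent → homo dimer (k = 0.00260 M⁻¹ s⁻¹)
    catalyst intermediate C → free catalyst + target (k = 2.70 × 10⁻⁵ s⁻¹)

**Parked substrate.** At 8.00 d birch holds reagent 0% of its charge and catalyst intermediate A, the resting state, at >99.9% of the catalyst charged. The parked share 20.0% plus substrate 0.923% gives 20.9%, against the gain of 21 points. The loss of reagent to homo dimer is at most the largest single effect behind this gain: in the run without that loss, north-west gains 0 points instead of 21 points. A neighbour flask, charged like birch but with 5.0 × 10⁻⁴ M of free catalyst, has a parked share of 5.00%, and at 8.00 d it holds 5.00% of its substrate charge as catalyst intermediate A.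

(The runs come from a simulation with made-up constants; noise was put on by code.)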